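**Strategy.** The trimer is cut at both C4–C8 interflavan bonds into three copies of one block, penta-O-benzyl-(−)-epigallocatechin, rejoined by two Lewis-acid 4β→8 arylations. The block is built de novo. In its ring C (O1–C2–C3–C4–C4a–C8a) the O1–C2(aryl) unit is read as an aryl gallate ester and C3–C4 as an allyl group on ring A. One titanium-methylidene operation (ester methylenation, then ring-closing metathesis) joins the ester carbon to the inner allyl carbon as the C2=C3 bond of a 4H-chromene. Hydroboration–oxidation and a dynamic-kinetic transfer hydrogenation of the resulting flavan-3-one then set the 2R,3R-cis pair.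

Key step: step 4

Remark: short-lived cations in steps 7, 9 and 10 carry no compound number. In step 6 the sense of induction of the complex is not assigned in advance.

**Step 1**
Reactants: 1 3,5-bis(benzyloxy)phenol; 2 allyl bromide
Product: 3 1-(allyloxy)-3,5-bis(benzyloxy)benzene
Conditions: K2CO3, acetone, reflux
Reagents that add atoms: none
Why: Williamson ether synthesis, the phenoxide being alkylated on oxygen by the primary allylic bromide.

**Step 2**
Reactants: 3 1-(allyloxy)-3,5-bis(benzyloxy)benzene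
Product: 5 2-allyl-3,5-bis(benzyloxy)phenol, via 6-allylcyclohexadienone 4 (not isolated)
Conditions: N,N-diethylaniline, 190 °C, sealed tube
Reagents that add atoms: none
Why: aromatic Claisen rearrangement ([3,3]-sigmatropic shift, then tautomerisation); the two ortho positions are equivalent, so one 2-allylphenol should result.

**Step 3**
Reactants: 5 2-allyl-3,5-bis(benzyloxy)phenol; 6 3,4,5-tris(benzyloxy)benzoic acid
Product: 7 2-allyl-3,5-bis(benzyloxy)phenyl 3,4,5-tris(benzyloxy)benzoate
Conditions: DCC, DMAP (cat.), CH2Cl2, rt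
Reagents that add atoms: none
Why: Steglich esterification, DMAP relaying the acyl group to the moderately hindered phenol.

**Step 4**
Reactants: 7 2-allyl-3,5-bis(benzyloxy)phenyl 3,4,5-tris(benzyloxy)benzoate
Product: 9 5,7-bis(benzyloxy)-2-[3,4,5-tris(benzyloxy)phenyl]-4H-chromene, via 1-arylvinyl ether 8 (not isolated)
Conditions: Tebbe reagent Cp2Ti(μ-Cl)(μ-CH2)AlMe2 (4 equiv), pyridine (cat.), THF (0.01 M), 0 °C to rt, then reflux; aqueous NaOH quench, basic alumina
Reagents that add atoms: none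
Why: The titanocene methylidene released from the Tebbe reagent first methylenates the only ester carbonyl through an oxatitanacyclobutane to give enol ether 8; excess methylidene then picks up the terminal allyl alkene and closes the ring by [2+2]/retro-[2+2] metathesis onto the 1,1-disubstituted enol ether, expelling ethylene. The closest known reaction type is the one-pot titanium-mediated olefinic-ester cyclisation to cyclic enol ethers (carbonyl methylenation followed by ring-closing metathesis). Ring C closes as a six-membered ring with the new C2=C3 bond endocyclic, the ortho-disposed arene holding the two alkenes within reach. No stereocentre is created here; C2 and C3 become stereogenic in steps 5 and 6. The step needs chemoselectivity for the aryl ester, which is secured because benzyl ethers and electron-rich arenes are inert to titanium alkylidenes. It also needs cyclisation to win over allyl isomerisation or intermolecular metathesis, which the ortho relationship, high dilution and loss of ethylene should favour.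

**Step 5**
Reactants: 9 5,7-bis(benzyloxy)-2-[3,4,5-tris(benzyloxy)phenyl]-4H-chromene
Product: 11 racemic 5,7-bis(benzyloxy)-2-[3,4,5-tris(benzyloxy)phenyl]chroman-3-one, via trans-3-borylflavan 10 (not isolated)
Conditions: BH3·THF, THF, 0 °C to rt; then N-methylmorpholine N-oxide (excess), tetrapropylammonium perruthenate (n-Pr4N)(RuO4) (5 mol %), 4 Å molecular sieves, CH2Cl2, rt
Reagents that add atoms: N-methylmorpholine N-oxide C[N+]1([O-])CCOCC1
Why: hydroboration places boron on C3, the β-carbon of the enol ether, and the amine oxide/perruthenate couple oxidises the C–B bond through the alcohol level to the ketone (one-pot hydroboration–oxidation of an alkene to a ketone), so the C3 configuration of the borane is irrelevant.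

**Step 6**
Reactants: 11 racemic 5,7-bis(benzyloxy)-2-[3,4,5-tris(benzyloxy)phenyl]chroman-3-one
Product: 12 (2R,3R)-5,7-bis(benzyloxy)-2-[3,4,5-tris(benzyloxy)phenyl]chroman-3-ol (penta-O-benzyl-(−)-epigallocatechin)
Conditions: RuCl(TsDPEN)(p-cymene) (2 mol %, enantiomer chosen for the 2R,3R configuration of 12), HCO2H/Et3N (2:5), DMF, 40 °C
Reagents that add atoms: none
Why: Noyori-type asymmetric transfer hydrogenation under dynamic kinetic resolution: C2 (α to the ketone, benzylic and O-substituted) racemises through the enol in the amine-rich medium, the catalyst reduces one ketone enantiomer faster and delivers hydride anti to the 2-aryl group, which should give the 2,3-cis (2R,3R) alcohol.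

**Step 7**
Reactants: 12 penta-O-benzyl-(−)-epigallocatechin
Product: 13 4β-(2-ethoxyethoxy)-penta-O-benzyl-(−)-epigallocatechin (2,3-cis and 3,4-trans)
Conditions: DDQ (2 equiv), 2-ethoxyethanol (5 equiv), CH2Cl2, rt
Reagents that add atoms: 2-ethoxyethanol CCOCCO
Why: benzylic oxidation with DDQ, in which hydride abstraction from C4 gives a cation stabilised by the 5- and 7-ether oxygens that the alcohol traps anti to the axial 3-hydroxyl (4β).

**Step 8**
Reactants: 13 4β-(2-ethoxyethoxy)-penta-O-benzyl-(−)-epigallocatechin; 6 3,4,5-tris(benzyloxy)benzoic acid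
Product: 14 4β-(2-ethoxyethoxy)-penta-O-benzyl-(−)-epigallocatechin 3-O-[3,4,5-tris(benzyloxy)benzoate]
Conditions: DCC, DMAP, CH2Cl2, rt
Reagents that add atoms: none
Why: Steglich esterification of the axial 3-hydroxyl under neutral conditions that leave the acid-labile C4 ether untouched.

**Step 9**
Reactants: 14 galloylated C4 ether (1 equiv); 12 penta-O-benzyl-(−)-epigallocatechin (4 equiv)
Product: 15 octa-O-benzyl-epigallocatechin 3-O-gallate-(4β→8)-penta-O-benzyl-epigallocatechin
Conditions: Me3SiOTf (0.2 equiv), CH2Cl2, −78 to −40 °C; Et3N quench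
Reagents that add atoms: none
Why: Me3SiOTf ionises the C4 ether of 14 to a flavan-4-yl cation whose α-face is shielded by the neighbouring 3-O-acyl group, so C8 of 12 (the most nucleophilic arene position, used in excess to outrun self-condensation) attacks from the β-face in a Friedel–Crafts-type arylation that sets the 3,4-trans (4β→8) centre.

**Step 10**
Reactants: 13 4β-(2-ethoxyethoxy)-penta-O-benzyl-(−)-epigallocatechin (1 equiv); 15 protected dimer (2.5 equiv)
Product: 16 penta-O-benzyl-epigallocatechin-(4β→8)-octa-O-benzyl-epigallocatechin 3-O-gallate-(4β→8)-penta-O-benzyl-epigallocatechin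
Conditions: Me3SiOTf (0.3 equiv), CH2Cl2, −40 °C; Et3N quench
Reagents that add atoms: none
Why: the same Lewis-acid Friedel–Crafts-type arylation, the C4 cation from 13 being attacked anti to its axial 3-hydroxyl (4β) by C8 of the upper unit of 15, the most electron-rich and least hindered free position, while excess 15 limits electrophile self-condensation.

**Step 11**
Reactants: 16 protected trimer
Product: 17 epigallocatechin-(4β→8)-epigallocatechin 3-O-gallate-(4β→8)-epigallocatechin (CNP0278699.1)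
Conditions: H2 (1 atm), Pd(OH)2/C, THF/MeOH/H2O, rt; filtration and lyophilisation under inert gas
Reagents that add atoms: none
Why: hydrogenolysis should cleave all eighteen benzyl ethers while the gallate ester, the interflavan bonds and the stereocentres are inert.

**Compound list**

1 | 3,5-bis(benzyloxy)phenol | Oc1cc(OCc2ccccc2)cc(OCc2ccccc2)c1 | starting material
2 | allyl bromide | C=CCBr | starting material
3 | 1-(allyloxy)-3,5-bis(benzyloxy)benzene | C=CCOc1cc(OCc2ccccc2)cc(OCc2ccccc2)c1 | intermediate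
4 | 6-allyl-3,5-bis(benzyloxy)cyclohexa-2,4-dien-1-one (not isolated) | C=CCC1C(=O)C=C(OCc2ccccc2)C=C1OCc1ccccc1 | intermediate
5 | 2-allyl-3,5-bis(benzyloxy)phenol | C=CCc1c(O)cc(OCc2ccccc2)cc1OCc1ccccc1 | intermediate
6 | 3,4,5-tris(benzyloxy)benzoic acid | OC(=O)c1cc(OCc2ccccc2)c(OCc2ccccc2)c(OCc2ccccc2)c1 | starting material
7 | 2-allyl-3,5-bis(benzyloxy)phenyl 3,4,5-tris(benzyloxy)benzoate | C=CCc1c(OC(=O)c2cc(OCc3ccccc3)c(OCc3ccccc3)c(OCc3ccccc3)c2)cc(OCc2ccccc2)cc1OCc1ccccc1 | intermediate
8 | 2-allyl-3,5-bis(benzyloxy)phenyl 1-[3,4,5-tris(benzyloxy)phenyl]vinyl ether (not isolated) | C=CCc1c(OC(=C)c2cc(OCc3ccccc3)c(OCc3ccccc3)c(OCc3ccccc3)c2)cc(OCc2ccccc2)cc1OCc1ccccc1 | intermediate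
9 | 5,7-bis(benzyloxy)-2-[3,4,5-tris(benzyloxy)phenyl]-4H-chromene | O1C(c2cc(OCc3ccccc3)c(OCc3ccccc3)c(OCc3ccccc3)c2)=CCc2c1cc(OCc1ccccc1)cc2OCc1ccccc1 | intermediate
10 | racemic trans-3-boryl-5,7-bis(benzyloxy)-2-[3,4,5-tris(benzyloxy)phenyl]chroman (not isolated; one enantiomer drawn) | B[C@H]1Cc2c(OCc3ccccc3)cc(OCc3ccccc3)cc2O[C@@H]1c1cc(OCc2ccccc2)c(OCc2ccccc2)c(OCc2ccccc2)c1 | intermediate
11 | racemic 5,7-bis(benzyloxy)-2-[3,4,5-tris(benzyloxy)phenyl]chroman-3-one | O=C1Cc2c(OCc3ccccc3)cc(OCc3ccccc3)cc2OC1c1cc(OCc2ccccc2)c(OCc2ccccc2)c(OCc2ccccc2)c1 | intermediate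
12 | (2R,3R)-5,7-bis(benzyloxy)-2-[3,4,5-tris(benzyloxy)phenyl]chroman-3-ol (penta-O-benzyl-(−)-epigallocatechin) | O[C@@H]1Cc2c(OCc3ccccc3)cc(OCc3ccccc3)cc2O[C@@H]1c1cc(OCc2ccccc2)c(OCc2ccccc2)c(OCc2ccccc2)c1 | intermediate
13 | 4β-(2-ethoxyethoxy)-penta-O-benzyl-(−)-epigallocatechin (2,3-cis, 3,4-trans) | CCOCCO[C@H]1c2c(OCc3ccccc3)cc(OCc3ccccc3)cc2O[C@H](c2cc(OCc3ccccc3)c(OCc3ccccc3)c(OCc3ccccc3)c2)[C@@H]1O | intermediate
14 | 4β-(2-ethoxyethoxy)-penta-O-benzyl-(−)-epigallocatechin 3-O-[3,4,5-tris(benzyloxy)benzoate] | CCOCCO[C@H]1c2c(OCc3ccccc3)cc(OCc3ccccc3)cc2O[C@H](c2cc(OCc3ccccc3)c(OCc3ccccc3)c(OCc3ccccc3)c2)[C@@H]1OC(=O)c1cc(OCc2ccccc2)c(OCc2ccccc2)c(OCc2ccccc2)c1 | intermediate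
15 | octa-O-benzyl-epigallocatechin 3-O-gallate-(4β→8)-penta-O-benzyl-epigallocatechin | O=C(O[C@@H]1[C@@H](c2c(OCc4ccccc4)cc(OCc4ccccc4)c3c2O[C@H](c2cc(OCc4ccccc4)c(OCc4ccccc4)c(OCc4ccccc4)c2)[C@H](O)C3)c2c(OCc3ccccc3)cc(OCc3ccccc3)cc2O[C@@H]1c1cc(OCc2ccccc2)c(OCc2ccccc2)c(OCc2ccccc2)c1)c1cc(OCc2ccccc2)c(OCc2ccccc2)c(OCc2ccccc2)c1 | intermediate
16 | penta-O-benzyl-epigallocatechin-(4β→8)-octa-O-benzyl-epigallocatechin 3-O-gallate-(4β→8)-penta-O-benzyl-epigallocatechin | O=C(O[C@@H]1[C@@H](c2c(OCc4ccccc4)cc(OCc4ccccc4)c3c2O[C@H](c2cc(OCc4ccccc4)c(OCc4ccccc4)c(OCc4ccccc4)c2)[C@H](O)C3)c2c(OCc3ccccc3)cc(OCc3ccccc3)c([C@H]3c4c(OCc5ccccc5)cc(OCc5ccccc5)cc4O[C@H](c4cc(OCc5ccccc5)c(OCc5ccccc5)c(OCc5ccccc5)c4)[C@@H]3O)c2O[C@@H]1c1cc(OCc2ccccc2)c(OCc2ccccc2)c(OCc2ccccc2)c1)c1cc(OCc2ccccc2)c(OCc2ccccc2)c(OCc2ccccc2)c1 | intermediate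
17 | epigallocatechin-(4β→8)-epigallocatechin 3-O-gallate-(4β→8)-epigallocatechin (CNP0278699.1) | O=C(O[C@@H]1[C@@H](c2c(O)cc(O)c3c2O[C@H](c2cc(O)c(O)c(O)c2)[C@H](O)C3)c2c(O)cc(O)c([C@H]3c4c(O)cc(O)cc4O[C@H](c4cc(O)c(O)c(O)c4)[C@@H]3O)c2O[C@@H]1c1cc(O)c(O)c(O)c1)c1cc(O)c(O)c(O)c1 | target

**Totals.** Total step count: 11. Longest linear sequence: 11 steps (1 → 12 → 13 → 14 → 15 → 16 → 17; compounds 12 and 13 are each used twice).

**Steps most likely to fail**

Step 4. The methylidene may stop at the acyclic enol ether, or the allyl double bond may shift into conjugation with ring A before the ring closes. The fallback replaces metathesis by a reductive carbonyl coupling and sets out from 7. Dihydroxylation of the allyl group (OsO4 cat., N-methylmorpholine N-oxide, acetone/H2O) should give the diol F1, and NaIO4 should cleave it to the arylacetaldehyde F2. Slow addition of F2 to low-valent titanium (TiCl3, Zn(Cu) couple, DME, reflux) should couple the aldehyde and ester carbonyls in a McMurry-type oxo-ester cyclisation, forming the same C2=C3 bond and returning to the route at 9.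

Step 6. Racemisation at C2 may be slower than reduction, or the catalyst may discriminate the two ketone faces poorly, which would erode both enantiomeric purity and the cis:trans ratio. The fallback replaces asymmetric catalysis by substrate-controlled reduction and resolution and sets out from 11. LiBH(s-Bu)3 in THF at −78 °C should deliver hydride anti to the 2-aryl group and give the racemic cis-alcohol F3. Preparative chromatography of F3 on a chiral stationary phase should then give the (2R,3R) enantiomer, returning to the route at 12.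

Step 10. The electrophile may condense with its own C8, and the product may be extended further at the C8 of its new top unit, giving oligomers. The fallback blocks that position and sets out from 13. NBS in CH2Cl2 at −78 °C should brominate C8 to give the 8-bromo ether F4. F4 can then be coupled with 15 in equimolar amount (Me3SiOTf, CH2Cl2, −40 °C) to give the 8-bromo protected trimer F5, which can neither self-condense nor grow. Hydrogenolysis of F5 (H2, Pd(OH)2/C, Et3N, THF/MeOH/H2O) should remove the bromine together with the benzyl groups, returning to the route at 17.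

**Further compounds**

F1 | step 4 | 3,5-bis(benzyloxy)-2-(2,3-dihydroxypropyl)phenyl 3,4,5-tris(benzyloxy)benzoate | OCC(O)Cc1c(OC(=O)c2cc(OCc3ccccc3)c(OCc3ccccc3)c(OCc3ccccc3)c2)cc(OCc2ccccc2)cc1OCc1ccccc1
F2 | step 4 | 3,5-bis(benzyloxy)-2-(2-oxoethyl)phenyl 3,4,5-tris(benzyloxy)benzoate | O=CCc1c(OC(=O)c2cc(OCc3ccccc3)c(OCc3ccccc3)c(OCc3ccccc3)c2)cc(OCc2ccccc2)cc1OCc1ccccc1
F3 | step 6 | racemic cis-5,7-bis(benzyloxy)-2-[3,4,5-tris(benzyloxy)phenyl]chroman-3-ol (both enantiomers) | O[C@@H]1Cc2c(OCc3ccccc3)cc(OCc3ccccc3)cc2O[C@@H]1c1cc(OCc2ccccc2)c(OCc2ccccc2)c(OCc2ccccc2)c1.O[C@H]1Cc2c(OCc3ccccc3)cc(OCc3ccccc3)cc2O[C@H]1c1cc(OCc2ccccc2)c(OCc2ccccc2)c(OCc2ccccc2)c1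
F4 | step 10 | 8-bromo-4β-(2-ethoxyethoxy)-penta-O-benzyl-(−)-epigallocatechin | CCOCCO[C@H]1c2c(OCc3ccccc3)cc(OCc3ccccc3)c(Br)c2O[C@H](c2cc(OCc3ccccc3)c(OCc3ccccc3)c(OCc3ccccc3)c2)[C@@H]1O
F5 | step 10 | protected trimer 16 carrying bromine at C8 of its top unit | O=C(O[C@@H]1[C@@H](c2c(OCc4ccccc4)cc(OCc4ccccc4)c3c2O[C@H](c2cc(OCc4ccccc4)c(OCc4ccccc4)c(OCc4ccccc4)c2)[C@H](O)C3)c2c(OCc3ccccc3)cc(OCc3ccccc3)c([C@H]3c4c(OCc5ccccc5)cc(OCc5ccccc5)c(Br)c4O[C@H](c4cc(OCc5ccccc5)c(OCc5ccccc5)c(OCc5ccccc5)c4)[C@@H]3O)c2O[C@@H]1c1cc(OCc2ccccc2)c(OCc2ccccc2)c(OCc2ccccc2)c1)c1cc(OCc2ccccc2)c(OCc2ccccc2)c(OCc2ccccc2)c1
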